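The six-membered ring (C1 = chain-bearing carbinol, C2=C3 alkene, C4 and C5 carbinols, C6 methylene) is grown from a five-membered one. The key step exploits that C2 is a lone vinylic CH between C1 and C3: the other five carbons (C1, C3, C4, C5, C6) are the ring of commercial (R)-4-silyloxycyclopentenone. Its regiodefined silyl enol ether is cyclopropanated and the shared C1–C3 bond is cleaved oxidatively with FeCl3, giving (S)-5-silyloxycyclohex-2-enone with C5 untouched. That centre then steers an epoxide to C1 and a hydroxyl to C4, and a Wharton transposition delivers the C1 carbinol and the C2=C3 alkene.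

Key step: step 5

Remark: ring positions are numbered as in the target throughout (C1 chain-bearing carbinol, C2=C3, C4, C5, C6), also for the six-membered intermediates; 8, 9 and 12 are diastereomer mixtures at centres that the following step erases.

Step 1
Reactants: 1 (E)-hex-1-en-1-ylboronic acid
Product: 2 (E)-1-iodohex-1-ene
Conditions: NaOH (aq, 3 equiv), Et2O, 0 °C; then I2 (1.1 equiv), 0 °C
Reagents that add atoms: iodine, [I][I]
Why: Iododeboronation of the (E)-alkenylboronate formed with hydroxide proceeds with retention at the sp2 carbon, so the E geometry of the future chain alkene is carried over unchanged from commercial 1.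

Step 2
Reactants: 3 11-chloroundec-1-ene; 2 (E)-1-iodohex-1-ene
Product: 5 (E)-17-chloroheptadec-5-ene, via 9-(11-chloroundecyl)-9-borabicyclo[3.3.1]nonane 4 (not isolated)
Conditions: 9-borabicyclo[3.3.1]nonane (9-BBN-H, 0.5 M in THF, 1.05 equiv), THF, 0 °C to rt; then 2, Pd(dppf)Cl2 (3 mol %), NaOH (3 M aq), THF, 50 °C
Reagents that add atoms: none
Why: Anti-Markovnikov hydroboration of the terminal alkene followed by B-alkyl Suzuki–Miyaura coupling with the alkenyl iodide should form the C(sp3)–C(sp2) bond with retention of the E geometry, the primary chloride being inert to the palladium catalyst.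

Step 3
Reactants: 6 (R)-4-(tert-butyldimethylsilyloxy)cyclopent-2-en-1-one
Product: 7 (S)-4-(tert-butyldimethylsilyloxy)-1-(triethylsilyloxy)cyclopent-1-ene
Conditions: Et3SiH (1.2 equiv), RhCl(PPh3)3 (1 mol %), THF, 50 °C
Reagents that add atoms: triethylsilane, CC[SiH](CC)CC
Why: Rhodium-catalysed 1,4-hydrosilylation of the enone should give the silyl enol ether regiospecifically at the former enone C=C, remote from the silyloxy-bearing stereocentre, which is not touched and which thereby fixes the place of the later ring enlargement.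

Step 4
Reactants: 7 (S)-4-(tert-butyldimethylsilyloxy)-1-(triethylsilyloxy)cyclopent-1-ene
Product: 8 (3S)-3-(tert-butyldimethylsilyloxy)-1-(triethylsilyloxy)bicyclo[3.1.0]hexane (cyclopropane diastereomers, anti to the silyloxy group expected as the major one)
Conditions: ZnEt2 (1.5 equiv), CH2I2 (3 equiv), CH2Cl2, 0 °C to rt
Reagents that add atoms: diiodomethane, ICI
Why: Simmons–Smith cyclopropanation under Furukawa conditions should add the methylene to the electron-rich enol ether, mainly anti to the silyloxy group, and the two new ring-fusion centres need no control because step 5 erases both.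

Step 5
Reactants: 8 (3S)-3-(tert-butyldimethylsilyloxy)-1-(triethylsilyloxy)bicyclo[3.1.0]hexane
Product: 10 (S)-5-(tert-butyldimethylsilyloxy)cyclohex-2-en-1-one, via (5R)-3-chloro-5-(tert-butyldimethylsilyloxy)cyclohexan-1-one 9 (not isolated)
Conditions: FeCl3 (2.2 equiv), pyridine (1 equiv), DMF, 0 °C; then NaOAc (3 equiv), MeOH, rt
Reagents that add atoms: none
Why: FeCl3 oxidises the silyloxycyclopropane by one electron, with loss of the silyl group as Et3SiCl, to a cyclopropyloxy radical that undergoes β-scission of the ring-fusion bond to the ring-enlarged β-keto radical; chlorine transfer from a second FeCl3 gives the 3-chlorocyclohexanone 9, and NaOAc removes HCl by an E1cB process to give the enone. The closest known reaction type is the Ito–Saegusa one-carbon ring expansion of cycloalkanone silyl enol ethers through siloxycyclopropanes. No ring is closed by cyclisation: the six-membered ring arises from the five-membered ring of the bicyclo[3.1.0]hexane by cleavage of the bond it shares with the cyclopropane, so that the cyclopropane methylene becomes ring atom C2. No stereocentre is created in 10 (the C–Cl centre of 9 is erased on elimination), and the silyloxy-bearing carbon C5 takes no part, so its configuration is kept. The step needs cleavage of the internal rather than an external cyclopropane bond, which the substrate secures because only internal scission gives a secondary, ring-expanded radical; it also needs loss of HCl rather than of silanol, which is secured because chloride sits β to the carbonyl on the C2 side and is by far the better leaving group under the weak base.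

Step 6
Reactants: 5 (E)-17-chloroheptadec-5-ene; 10 (S)-5-(tert-butyldimethylsilyloxy)cyclohex-2-en-1-one
Product: 12 (5S)-5-(tert-butyldimethylsilyloxy)-1-[(E)-heptadec-12-en-1-yl]cyclohex-2-en-1-ol (both C1 epimers), via (E)-heptadec-12-en-1-ylmagnesium chloride 11 (not isolated)
Conditions: Mg turnings, I2 (cat.), THF, reflux; then LaCl3·2LiCl (0.3 equiv), 10, THF, −78 °C; aq NH4Cl
Reagents that add atoms: none
Why: Grignard 1,2-addition to the enone carbonyl, assisted by the oxophilic lanthanum salt to suppress enolisation and β-elimination of the silyloxy group, should give the tertiary allylic alcohol, whose C1 configuration is irrelevant because C1 becomes sp2 in step 7.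

Step 7
Reactants: 12 (5S)-5-(tert-butyldimethylsilyloxy)-1-[(E)-heptadec-12-en-1-yl]cyclohex-2-en-1-ol
Product: 13 (R)-5-(tert-butyldimethylsilyloxy)-3-[(E)-heptadec-12-en-1-yl]cyclohex-2-en-1-one
Conditions: pyridinium chlorochromate (C5H5NH)[CrO3Cl] (2 equiv), 4 Å molecular sieves, CH2Cl2, rt
Reagents that add atoms: pyridinium chlorochromate, [O-][Cr](=O)(=O)Cl.c1cc[nH+]cc1
Why: Dauben–Babler oxidative transposition, in which the tertiary allylic chromate ester shifts by a [3,3] process to C3 and is oxidised there, should move the carbonyl to C3 and leave the chain on the β-carbon C1 of the new enone without touching C5.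

Step 8
Reactants: 13 (R)-5-(tert-butyldimethylsilyloxy)-3-[(E)-heptadec-12-en-1-yl]cyclohex-2-en-1-one
Product: 14 (1R,4R,6R)-4-(tert-butyldimethylsilyloxy)-6-[(E)-heptadec-12-en-1-yl]-7-oxabicyclo[4.1.0]heptan-2-one
Conditions: H2O2 (30% aq, 3 equiv), NaOH (aq, 0.3 equiv), MeOH, −10 to 0 °C
Reagents that add atoms: hydrogen peroxide, OO
Why: Weitz–Scheffer epoxidation, in which hydroperoxide adds axially to the β-carbon C1 anti to the C5 silyloxy group (the 3,5-trans preference of 5-substituted cyclohexenones) and the enolate then closes the ring, should set C1 and C2 with the epoxide oxygen trans to the C5 oxygen.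

Step 9
Reactants: 14 (1R,4R,6R)-4-(tert-butyldimethylsilyloxy)-6-[(E)-heptadec-12-en-1-yl]-7-oxabicyclo[4.1.0]heptan-2-one
Product: 16 (1R,3S,4R,6R)-4-(tert-butyldimethylsilyloxy)-6-[(E)-heptadec-12-en-1-yl]-3-hydroxy-7-oxabicyclo[4.1.0]heptan-2-one, via potassium enolate 15 (not isolated)
Conditions: KN(SiMe3)2 (1.1 equiv), THF, −78 °C; then 2-(phenylsulfonyl)-3-phenyloxaziridine (1.3 equiv), −78 °C; aq NH4Cl
Reagents that add atoms: 2-(phenylsulfonyl)-3-phenyloxaziridine, O=S(=O)(c1ccccc1)N1OC1c1ccccc1
Why: Davis oxidation of the kinetic potassium enolate, which forms towards C4 because the epoxide carbon C2 is not deprotonated, should deliver oxygen to the enolate face anti to the adjacent C5 silyloxy group and so set the C4 hydroxyl trans to the C5 oxygen and cis to the epoxide.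

Step 10
Reactants: 16 (1R,3S,4R,6R)-4-(tert-butyldimethylsilyloxy)-6-[(E)-heptadec-12-en-1-yl]-3-hydroxy-7-oxabicyclo[4.1.0]heptan-2-one
Product: 18 (1R,4R,5R)-5-(tert-butyldimethylsilyloxy)-1-[(E)-heptadec-12-en-1-yl]cyclohex-2-ene-1,4-diol, via epoxy hydrazone 17 (not isolated)
Conditions: N2H4·H2O (3 equiv), AcOH (0.2 equiv), MeOH, 0 °C to rt, under argon
Reagents that add atoms: none
Why: Wharton transposition, in which the epoxy hydrazone opens to an allylic diazene that loses N2, should convert C3 into a vinylic CH, form the C2=C3 double bond and leave the epoxide oxygen as the tertiary C1 hydroxyl with its configuration retained.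

Step 11
Reactants: 18 (1R,4R,5R)-5-(tert-butyldimethylsilyloxy)-1-[(E)-heptadec-12-en-1-yl]cyclohex-2-ene-1,4-diol
Product: 19 (1R,4R,5R)-1-[(E)-heptadec-12-en-1-yl]cyclohex-2-ene-1,4,5-triol
Conditions: Bu4NF (1.5 equiv), THF, 0 °C to rt
Reagents that add atoms: none
Why: Fluoride-mediated desilylation should free the C5 hydroxyl under non-acidic conditions that spare the acid-sensitive tertiary allylic alcohol and all three stereocentres.

Compound list

1 | (E)-hex-1-en-1-ylboronic acid | CCCC/C=C/B(O)O | starting material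
2 | (E)-1-iodohex-1-ene | CCCC/C=C/I | intermediate
3 | 11-chloroundec-1-ene | C=CCCCCCCCCCCl | starting material
4 | 9-(11-chloroundecyl)-9-borabicyclo[3.3.1]nonane | ClCCCCCCCCCCCB1C2CCCC1CCC2 | intermediate (not isolated)
5 | (E)-17-chloroheptadec-5-ene | CCCC/C=C/CCCCCCCCCCCCl | intermediate
6 | (R)-4-(tert-butyldimethylsilyloxy)cyclopent-2-en-1-one | O=C1C=C[C@H](O[Si](C)(C)C(C)(C)C)C1 | starting material
7 | (S)-4-(tert-butyldimethylsilyloxy)-1-(triethylsilyloxy)cyclopent-1-ene | CC[Si](CC)(CC)OC1=CC[C@H](O[Si](C)(C)C(C)(C)C)C1 | intermediate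
8 | (3S)-3-(tert-butyldimethylsilyloxy)-1-(triethylsilyloxy)bicyclo[3.1.0]hexane (anti cyclopropane drawn; both cyclopropane diastereomers converge) | CC[Si](CC)(CC)O[C@]12C[C@H]1C[C@H](O[Si](C)(C)C(C)(C)C)C2 | intermediate
9 | (5R)-3-chloro-5-(tert-butyldimethylsilyloxy)cyclohexan-1-one (C3 epimers) | O=C1CC(Cl)C[C@H](O[Si](C)(C)C(C)(C)C)C1 | intermediate (not isolated)
10 | (S)-5-(tert-butyldimethylsilyloxy)cyclohex-2-en-1-one | O=C1C=CC[C@H](O[Si](C)(C)C(C)(C)C)C1 | intermediate
11 | (E)-heptadec-12-en-1-ylmagnesium chloride | CCCC/C=C/CCCCCCCCCCC[Mg]Cl | intermediate (not isolated)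
12 | (5S)-5-(tert-butyldimethylsilyloxy)-1-[(E)-heptadec-12-en-1-yl]cyclohex-2-en-1-ol (C1 epimers) | CCCC/C=C/CCCCCCCCCCCC1(O)C=CC[C@H](O[Si](C)(C)C(C)(C)C)C1 | intermediate
13 | (R)-5-(tert-butyldimethylsilyloxy)-3-[(E)-heptadec-12-en-1-yl]cyclohex-2-en-1-one | CCCC/C=C/CCCCCCCCCCCC1=CC(=O)C[C@H](O[Si](C)(C)C(C)(C)C)C1 | intermediate
14 | (1R,4R,6R)-4-(tert-butyldimethylsilyloxy)-6-[(E)-heptadec-12-en-1-yl]-7-oxabicyclo[4.1.0]heptan-2-one | CCCC/C=C/CCCCCCCCCCC[C@@]12C[C@@H](O[Si](C)(C)C(C)(C)C)CC(=O)[C@@H]1O2 | intermediate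
15 | potassium 4-(tert-butyldimethylsilyloxy)-6-[(E)-heptadec-12-en-1-yl]-7-oxabicyclo[4.1.0]hept-2-en-2-olate (enolate of 14, stereocentres as in 14) | CCCC/C=C/CCCCCCCCCCC[C@@]12C[C@@H](O[Si](C)(C)C(C)(C)C)C=C([O-])[C@@H]1O2.[K+] | intermediate (not isolated)
16 | (1R,3S,4R,6R)-4-(tert-butyldimethylsilyloxy)-6-[(E)-heptadec-12-en-1-yl]-3-hydroxy-7-oxabicyclo[4.1.0]heptan-2-one | CCCC/C=C/CCCCCCCCCCC[C@@]12C[C@@H](O[Si](C)(C)C(C)(C)C)[C@H](O)C(=O)[C@@H]1O2 | intermediate
17 | hydrazone of 16 at the ketone carbon (stereocentres as in 16) | CCCC/C=C/CCCCCCCCCCC[C@@]12C[C@@H](O[Si](C)(C)C(C)(C)C)[C@H](O)C(=NN)[C@@H]1O2 | intermediate (not isolated)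
18 | (1R,4R,5R)-5-(tert-butyldimethylsilyloxy)-1-[(E)-heptadec-12-en-1-yl]cyclohex-2-ene-1,4-diol | CCCC/C=C/CCCCCCCCCCC[C@]1(O)C=C[C@@H](O)[C@H](O[Si](C)(C)C(C)(C)C)C1 | intermediate
19 | (1R,4R,5R)-1-[(E)-heptadec-12-en-1-yl]cyclohex-2-ene-1,4,5-triol (ring numbered from the chain-bearing carbon) | CCCC/C=C/CCCCCCCCCCC[C@]1(O)C=C[C@@H](O)[C@H](O)C1 | target

Total step count: 11. Longest linear sequence: 9 steps (6 to 19, steps 3 to 11).

Steps most likely to fail

1. Step 5 (key step). The oxidative opening may cleave an external cyclopropane bond so that the ring does not grow, the Lewis-acidic iron salt may strip a silyl ether, or the base stage may expel silanol from the β-silyloxy ketone and aromatise the ring. The fallback runs from 7 back to 10 and enlarges the ring by an electrocyclic instead of a radical opening. Dibromocarbene (CHBr3, KOC(CH3)3, pentane, −20 °C) is added to 7 to give (3S)-6,6-dibromo-3-(tert-butyldimethylsilyloxy)-1-(triethylsilyloxy)bicyclo[3.1.0]hexane F1. On heating in toluene this adduct should open in a disrotatory cyclopropyl-to-allyl process, with loss of bromide and of the triethylsilyl group, to (S)-2-bromo-5-(tert-butyldimethylsilyloxy)cyclohex-2-en-1-one F2. Radical hydrodebromination (Bu3SnH, AIBN, benzene, 80 °C) then gives 10.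

2. Step 9. The enolate may expel the neighbouring silyloxy group by an E1cB process or open the epoxide, oxygen transfer may occur with poor facial selectivity, or the ketol may be oxidised further. The fallback runs from 13 back to 16 and introduces the C4 oxygen by radical α′-acetoxylation before the epoxide is made, so that no enolate of an epoxy ketone is needed. Heating 13 with Mn(OAc)3 in benzene should give (5R,6S)-6-acetoxy-5-(tert-butyldimethylsilyloxy)-3-[(E)-heptadec-12-en-1-yl]cyclohex-2-en-1-one F3, with the acetoxy group trans to the silyloxy group. Nucleophilic epoxidation with tert-butyl hydroperoxide and DBU in CH2Cl2 at 0 °C, again anti to the C5 silyloxy group, should give (1R,3S,4R,6R)-3-acetoxy-4-(tert-butyldimethylsilyloxy)-6-[(E)-heptadec-12-en-1-yl]-7-oxabicyclo[4.1.0]heptan-2-one F4. Brief methanolysis (K2CO3, MeOH, 0 °C) gives 16.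

3. Step 10. The epoxy hydrazone may fail to fragment cleanly: diimide formed from hydrazine may hydrogenate the alkenes, a pyrazoline may form, or the carbonyl may simply be reduced. The fallback runs from 16 to 19 and achieves the same 1,3-transposition by fragmentation of an epoxy carbinyl radical (Barton–McCombie type). The C4 hydroxyl of 16 is silylated (tert-butyldimethylsilyl triflate, 2,6-lutidine, CH2Cl2, −78 °C) to give (1R,3S,4R,6R)-3,4-bis(tert-butyldimethylsilyloxy)-6-[(E)-heptadec-12-en-1-yl]-7-oxabicyclo[4.1.0]heptan-2-one F5. Reduction with NaBH4 in MeOH at −20 °C gives 3,4-bis(tert-butyldimethylsilyloxy)-6-[(E)-heptadec-12-en-1-yl]-7-oxabicyclo[4.1.0]heptan-2-ol F6, of which either carbinol epimer serves. Acylation with 1,1′-thiocarbonyldiimidazole (DMAP, CH2Cl2, rt) gives the O-(imidazol-1-ylthiocarbonyl) derivative F7. Bu3SnH and AIBN in toluene at 100 °C should generate the C3 radical, which opens the epoxide to the C2=C3 alkene and a C1 alkoxy radical, and after hydrogen transfer gives (1R,4R,5R)-4,5-bis(tert-butyldimethylsilyloxy)-1-[(E)-heptadec-12-en-1-yl]cyclohex-2-en-1-ol F8. Bu4NF in THF removes both silyl groups and gives 19.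

Further compounds

F1 | step 5 | (3S)-6,6-dibromo-3-(tert-butyldimethylsilyloxy)-1-(triethylsilyloxy)bicyclo[3.1.0]hexane (cyclopropane diastereomers) | CC[Si](CC)(CC)OC12C[C@@H](O[Si](C)(C)C(C)(C)C)CC1C2(Br)Br
F2 | step 5 | (S)-2-bromo-5-(tert-butyldimethylsilyloxy)cyclohex-2-en-1-one | O=C1C(Br)=CC[C@H](O[Si](C)(C)C(C)(C)C)C1
F3 | step 9 | (5R,6S)-6-acetoxy-5-(tert-butyldimethylsilyloxy)-3-[(E)-heptadec-12-en-1-yl]cyclohex-2-en-1-one | CCCC/C=C/CCCCCCCCCCCC1=CC(=O)[C@@H](OC(C)=O)[C@H](O[Si](C)(C)C(C)(C)C)C1
F4 | step 9 | (1R,3S,4R,6R)-3-acetoxy-4-(tert-butyldimethylsilyloxy)-6-[(E)-heptadec-12-en-1-yl]-7-oxabicyclo[4.1.0]heptan-2-one | CCCC/C=C/CCCCCCCCCCC[C@@]12C[C@@H](O[Si](C)(C)C(C)(C)C)[C@H](OC(C)=O)C(=O)[C@@H]1O2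
F5 | step 10 | (1R,3S,4R,6R)-3,4-bis(tert-butyldimethylsilyloxy)-6-[(E)-heptadec-12-en-1-yl]-7-oxabicyclo[4.1.0]heptan-2-one | CCCC/C=C/CCCCCCCCCCC[C@@]12C[C@@H](O[Si](C)(C)C(C)(C)C)[C@H](O[Si](C)(C)C(C)(C)C)C(=O)[C@@H]1O2
F6 | step 10 | 3,4-bis(tert-butyldimethylsilyloxy)-6-[(E)-heptadec-12-en-1-yl]-7-oxabicyclo[4.1.0]heptan-2-ol (C2 epimers, other centres as in F5) | CCCC/C=C/CCCCCCCCCCC[C@@]12C[C@@H](O[Si](C)(C)C(C)(C)C)[C@H](O[Si](C)(C)C(C)(C)C)C(O)[C@@H]1O2
F7 | step 10 | O-{3,4-bis(tert-butyldimethylsilyloxy)-6-[(E)-heptadec-12-en-1-yl]-7-oxabicyclo[4.1.0]heptan-2-yl} 1H-imidazole-1-carbothioate | CCCC/C=C/CCCCCCCCCCC[C@@]12C[C@@H](O[Si](C)(C)C(C)(C)C)[C@H](O[Si](C)(C)C(C)(C)C)C(OC(=S)n3ccnc3)[C@@H]1O2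
F8 | step 10 | (1R,4R,5R)-4,5-bis(tert-butyldimethylsilyloxy)-1-[(E)-heptadec-12-en-1-yl]cyclohex-2-en-1-ol | CCCC/C=C/CCCCCCCCCCC[C@]1(O)C=C[C@@H](O[Si](C)(C)C(C)(C)C)[C@H](O[Si](C)(C)C(C)(C)C)C1
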